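**Retrosynthetic overview**
- Mulberrofuran L is taken back to its bis(methoxymethyl) ether on the 2-aryl ring; the last operation is acetal cleavage.
- The furan ring, the only ring that is made, is opened at C3–C3a (palladium-catalysed intramolecular C–H alkenylation of a (Z)-β-bromovinyl aryl ether) and then at O1–C2 (anti addition of a phenoxide to a 1-bromoalkyne).
- The fragments are 2-geranylresorcinol (resorcinol bis(MOM) ether, lithiation at C2, copper-mediated geranylation, unmasking) and 1-(bromoethynyl)-3,5-bis(methoxymethoxy)benzene (from 3,5-dihydroxybenzaldehyde by dibromo-olefination and dehydrobromination).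
- Feature on which the strategy rests: C7 of the benzofuran, which carries the geranyl chain, lies between C7a–O1 and C6–OH. The benzo ring is therefore a symmetric 2-geranylresorcinol: either hydroxyl can become O1, and the one unsubstituted carbon next to that oxygen is the future C3a.
- Ring order: both benzene rings are bought; the geranyl–arene bond is made first, then O1–C2, and the furan is closed last through C3–C3a.

Key step: step 8

Remark: geranyl = (2E)-3,7-dimethylocta-2,6-dien-1-yl and MOM = methoxymethyl throughout; the bromovinyl ether is isolated before the palladium step so that the excess diol of step 7 is removed.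

**Step 1**
Reactants: 1 resorcinol
Product: 2 1,3-bis(methoxymethoxy)benzene
Conditions: MOMCl (2.5 equiv), i-Pr2NEt (3 equiv), CH2Cl2, 0 °C to rt
Reagents that add atoms: chloromethyl methyl ether (MOMCl), COCCl
Why: Both phenols should be O-alkylated by the highly electrophilic α-chloro ether under amine base (Williamson-type etherification), giving acetals that tolerate organolithiums and direct metalation.

**Step 2**
Reactants: 2 1,3-bis(methoxymethoxy)benzene; 3 geranyl bromide [(2E)-1-bromo-3,7-dimethylocta-2,6-diene]
Product: 6 2-geranyl-1,3-bis(methoxymethoxy)benzene, via 2-lithio-1,3-bis(methoxymethoxy)benzene 4 (not isolated), via arylcopper 5 (not isolated)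
Conditions: n-BuLi (1.1 equiv), THF, 0 °C to rt; CuI (1.0 equiv), −20 °C; then 3, −20 °C to rt
Reagents that add atoms: none
Why: The two acetal oxygens jointly direct n-BuLi to the carbon between them (directed ortho-metalation), and transmetalation to the aryl compound of monovalent copper lets the bromide be displaced at its primary carbon (copper-mediated SN2 allylic substitution) without allylic transposition, so the E alkene is carried over unchanged.

**Step 3**
Reactants: 6 2-geranyl-1,3-bis(methoxymethoxy)benzene
Product: 7 2-geranylresorcinol (2-geranylbenzene-1,3-diol)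
Conditions: HCl (1 M in MeOH), rt
Reagents that add atoms: none
Why: Aryl methoxymethyl ethers undergo acid-catalysed acetal exchange with methanol at room temperature, and under such dilute acid the trisubstituted alkenes are not expected to be protonated at a competitive rate.

**Step 4**
Reactants: 8 3,5-dihydroxybenzaldehyde
Product: 9 3,5-bis(methoxymethoxy)benzaldehyde
Conditions: MOMCl (2.5 equiv), i-Pr2NEt (3 equiv), CH2Cl2 (a little DMF for solubility), 0 °C to rt
Reagents that add atoms: chloromethyl methyl ether (MOMCl), COCCl
Why: Williamson-type O-alkylation of both phenols as in step 1; the aldehyde does not react with the chloro ether or the amine.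

**Step 5**
Reactants: 9 3,5-bis(methoxymethoxy)benzaldehyde
Product: 10 1-(2,2-dibromoethenyl)-3,5-bis(methoxymethoxy)benzene
Conditions: CBr4 (2 equiv), PPh3 (4 equiv), Et3N (1 equiv), CH2Cl2, 0 °C
Reagents that add atoms: carbon tetrabromide, BrC(Br)(Br)Br
Why: The ylide Ph3P=CBr2 formed in the flask should olefinate the aldehyde (Ramirez dibromo-olefination, first stage of the Corey–Fuchs sequence), and the Et3N buffer keeps traces of HBr from cleaving the acetals.

**Step 6**
Reactants: 10 1-(2,2-dibromoethenyl)-3,5-bis(methoxymethoxy)benzene
Product: 11 1-(bromoethynyl)-3,5-bis(methoxymethoxy)benzene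
Conditions: DBU (2 equiv), DMSO, 15–20 °C; aqueous NH4Cl work-up
Reagents that add atoms: none
Why: DBU in DMSO should remove HBr from the aryl 1,1-dibromoalkene by E2 elimination and stop at the 1-bromoalkyne, since no organometallic base is present that could exchange the remaining bromine.

**Step 7**
Reactants: 7 2-geranylresorcinol; 11 1-(bromoethynyl)-3,5-bis(methoxymethoxy)benzene
Product: 12 3-{[(Z)-1-[3,5-bis(methoxymethoxy)phenyl]-2-bromoethenyl]oxy}-2-geranylphenol
Conditions: 7 (3 equiv), K2CO3 (3 equiv), DMF, 110 °C, Ar; excess 7 recovered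
Reagents that add atoms: none
Why: The phenoxide should attack the aryl-bearing alkyne carbon to give a bromine-stabilised vinyl anion that is protonated anti to the incoming oxygen (base-mediated anti hydro-aryloxylation of a haloalkyne), which places O and Br cis (Z); the two hydroxyls of 7 are equivalent and the excess of diol should hold the reaction at mono-addition.

**Step 8**
Reactants: 12 3-{[(Z)-1-[3,5-bis(methoxymethoxy)phenyl]-2-bromoethenyl]oxy}-2-geranylphenol
Product: 13 2-[3,5-bis(methoxymethoxy)phenyl]-7-geranyl-1-benzofuran-6-ol
Conditions: Pd(OAc)2 (5 mol %), PPh3 (10 mol %), K2CO3 (3 equiv), DMF, 120 °C, Ar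
Reagents that add atoms: none
Why: PPh3 reduces Pd(OAc)2 to zerovalent palladium, which inserts into the vinyl C–Br bond with retention, so that the metal sits cis to the aryloxy group and is held beside the single free C–H ortho to the ether oxygen. Carbonate-assisted concerted metalation–deprotonation at that carbon gives a six-membered oxapalladacycle of divalent palladium, and C–C reductive elimination forms C3–C3a and returns zerovalent palladium; the closest known reaction type is the palladium-catalysed intramolecular direct C–H alkenylation of (Z)-2-bromovinyl aryl ethers to 2-substituted benzofurans. The furan ring is thus closed by bond formation between the former bromovinyl carbon and the arene carbon, a five-membered ring closure that is aromatic as soon as it forms, and no stereocentre is created (the Z geometry of 12 is consumed and the E alkene of the chain is not touched). The step needs site selectivity on the arene and chemoselectivity over Heck insertion: the other carbon ortho to the ether oxygen carries the geranyl group, the reacting carbon is para to the free phenoxide oxygen and therefore electron-rich, and the trisubstituted geranyl alkenes could only be reached through rings of seven or more members. The basic medium should leave the geranyl chain and both acetals intact, and the free hydroxyl needs no protection because it cannot reach the palladium centre within the molecule.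

**Step 9**
Reactants: 13 2-[3,5-bis(methoxymethoxy)phenyl]-7-geranyl-1-benzofuran-6-ol
Product: 14 Mulberrofuran L [5-(7-geranyl-6-hydroxy-1-benzofuran-2-yl)benzene-1,3-diol]
Conditions: HCl (1 M in MeOH), 0 °C to rt, Ar
Reagents that add atoms: none
Why: Acid-catalysed acetal exchange with methanol should free both phenols of the 2-aryl ring under conditions mild enough that cycloetherification of the C6 hydroxyl onto the neighbouring alkene does not compete.

**Compound list**
1 | resorcinol | Oc1cccc(O)c1 | starting material
2 | 1,3-bis(methoxymethoxy)benzene | COCOc1cccc(OCOC)c1 | intermediate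
3 | geranyl bromide, (2E)-1-bromo-3,7-dimethylocta-2,6-diene | CC(C)=CCC/C(C)=C/CBr | starting material
4 | 2-lithio-1,3-bis(methoxymethoxy)benzene | [Li]c1c(OCOC)cccc1OCOC | intermediate
5 | [2,6-bis(methoxymethoxy)phenyl]copper | [Cu]c1c(OCOC)cccc1OCOC | intermediate
6 | 2-geranyl-1,3-bis(methoxymethoxy)benzene | CC(C)=CCC/C(C)=C/Cc1c(OCOC)cccc1OCOC | intermediate
7 | 2-geranylresorcinol | CC(C)=CCC/C(C)=C/Cc1c(O)cccc1O | intermediate
8 | 3,5-dihydroxybenzaldehyde | O=Cc1cc(O)cc(O)c1 | starting material
9 | 3,5-bis(methoxymethoxy)benzaldehyde | O=Cc1cc(OCOC)cc(OCOC)c1 | intermediate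
10 | 1-(2,2-dibromoethenyl)-3,5-bis(methoxymethoxy)benzene | BrC(Br)=Cc1cc(OCOC)cc(OCOC)c1 | intermediate
11 | 1-(bromoethynyl)-3,5-bis(methoxymethoxy)benzene | BrC#Cc1cc(OCOC)cc(OCOC)c1 | intermediate
12 | 3-{[(Z)-1-[3,5-bis(methoxymethoxy)phenyl]-2-bromoethenyl]oxy}-2-geranylphenol | CC(C)=CCC/C(C)=C/Cc1c(O)cccc1O/C(=C\Br)c1cc(OCOC)cc(OCOC)c1 | intermediate
13 | 2-[3,5-bis(methoxymethoxy)phenyl]-7-geranyl-1-benzofuran-6-ol | CC(C)=CCC/C(C)=C/Cc1c(O)ccc2cc(-c3cc(OCOC)cc(OCOC)c3)oc12 | intermediate
14 | Mulberrofuran L | CC(C)=CCC/C(C)=C/Cc1c(O)ccc2cc(-c3cc(O)cc(O)c3)oc12 | target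

**Step count**
Total steps: 9. Longest linear sequence: 6 steps (steps 1, 2, 3, 7, 8, 9 from resorcinol; the aryl branch through steps 4, 5, 6, 7, 8, 9 is equally long).

**Steps most likely to fail**

1. Step 8. After oxidative addition the alkenylpalladium species may be lost to protodebromination, or the catalyst may be arrested by the free phenoxide, so that C–H palladation does not turn over and the furan does not close.
Fallback (sets out from 7 and 10, returns at 13): the two furan bonds are made in the opposite order, C3–C3a by cross-coupling and O1–C2 by cyclisation. Diol 7 would be mono-iodinated with one equivalent of I2 (NaHCO3, THF–H2O, 0 °C, slow addition) to give 4-iodo-2-geranylresorcinol F1. Dibromoalkene 10 would be treated with n-BuLi (2.1 equiv, THF, −78 °C) and carried through bromoalkyne 11 and the lithium acetylide F2 to give, after a water quench, 1-ethynyl-3,5-bis(methoxymethoxy)benzene F3. Sonogashira coupling of F1 with F3 (Pd(PPh3)2Cl2, CuI, Et3N, DMF, 60 °C) should give the ortho-alkynylphenol F4, which under the same conditions is expected to cyclise 5-endo-dig through the hydroxyl next to the alkyne to benzofuran 13, before step 9.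

2. Step 7. The second hydroxyl of the mono-adduct may add to another bromoalkyne, or the phenoxide flanked by the geranyl group may add so slowly that the bromoalkyne is consumed in side reactions.
Fallback (sets out from 7, returns at 14): the diol is desymmetrised by protection and not by stoichiometry. Treatment of 7 with one equivalent of MOMCl (i-Pr2NEt, CH2Cl2, 0 °C) would give, after separation from diol and bis-ether 6 (both recycled), 2-geranyl-3-(methoxymethoxy)phenol F5. This has a single nucleophilic oxygen and can be driven with excess 11 (K2CO3, DMF, 110 °C) to the tris(MOM) bromovinyl ether F6. Ring closure under the conditions of step 8 should give the 6-O-MOM benzofuran F7, and the acid treatment of step 9 then removes all three acetals to give 14.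

3. Step 9. Under protic acid the C6 hydroxyl may add to the protonated 2′,3′-alkene of the chain (chroman formation), or the alkenes may be solvolysed, faster than the acetals are cleaved.
Fallback (sets out from 8, returns at 14): the 2-aryl ring is carried as fluoride-labile 2-(trimethylsilyl)ethoxymethyl (SEM) ethers, so that the last step is basic. Aldehyde 8 with SEMCl (i-Pr2NEt, CH2Cl2) would give the bis(SEM) aldehyde F8. The conditions of steps 5 and 6 should then give the dibromoalkene F9 and the bromoalkyne F10. Addition of 7 as in step 7 should give the bromovinyl ether F11, and ring closure as in step 8 the bis(SEM) benzofuran F12. TBAF in THF–DMPU at 60 °C is expected to release both phenols and give 14 without acid.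

**Further compounds**
F1 | step 8 | 4-iodo-2-geranylresorcinol | CC(C)=CCC/C(C)=C/Cc1c(O)ccc(I)c1O
F2 | step 8 | lithium [3,5-bis(methoxymethoxy)phenyl]acetylide | [Li]C#Cc1cc(OCOC)cc(OCOC)c1
F3 | step 8 | 1-ethynyl-3,5-bis(methoxymethoxy)benzene | C#Cc1cc(OCOC)cc(OCOC)c1
F4 | step 8 | 4-{[3,5-bis(methoxymethoxy)phenyl]ethynyl}-2-geranylbenzene-1,3-diol | CC(C)=CCC/C(C)=C/Cc1c(O)ccc(C#Cc2cc(OCOC)cc(OCOC)c2)c1O
F5 | step 7 | 2-geranyl-3-(methoxymethoxy)phenol | CC(C)=CCC/C(C)=C/Cc1c(O)cccc1OCOC
F6 | step 7 | 1-{[(Z)-1-[3,5-bis(methoxymethoxy)phenyl]-2-bromoethenyl]oxy}-2-geranyl-3-(methoxymethoxy)benzene | CC(C)=CCC/C(C)=C/Cc1c(OCOC)cccc1O/C(=C\Br)c1cc(OCOC)cc(OCOC)c1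
F7 | step 7 | 2-[3,5-bis(methoxymethoxy)phenyl]-7-geranyl-6-(methoxymethoxy)-1-benzofuran | CC(C)=CCC/C(C)=C/Cc1c(OCOC)ccc2cc(-c3cc(OCOC)cc(OCOC)c3)oc12
F8 | step 9 | 3,5-bis{[2-(trimethylsilyl)ethoxy]methoxy}benzaldehyde | O=Cc1cc(OCOCC[Si](C)(C)C)cc(OCOCC[Si](C)(C)C)c1
F9 | step 9 | 1-(2,2-dibromoethenyl)-3,5-bis{[2-(trimethylsilyl)ethoxy]methoxy}benzene | BrC(Br)=Cc1cc(OCOCC[Si](C)(C)C)cc(OCOCC[Si](C)(C)C)c1
F10 | step 9 | 1-(bromoethynyl)-3,5-bis{[2-(trimethylsilyl)ethoxy]methoxy}benzene | BrC#Cc1cc(OCOCC[Si](C)(C)C)cc(OCOCC[Si](C)(C)C)c1
F11 | step 9 | 3-{[(Z)-1-(3,5-bis{[2-(trimethylsilyl)ethoxy]methoxy}phenyl)-2-bromoethenyl]oxy}-2-geranylphenol | CC(C)=CCC/C(C)=C/Cc1c(O)cccc1O/C(=C\Br)c1cc(OCOCC[Si](C)(C)C)cc(OCOCC[Si](C)(C)C)c1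
F12 | step 9 | 2-(3,5-bis{[2-(trimethylsilyl)ethoxy]methoxy}phenyl)-7-geranyl-1-benzofuran-6-ol | CC(C)=CCC/C(C)=C/Cc1c(O)ccc2cc(-c3cc(OCOCC[Si](C)(C)C)cc(OCOCC[Si](C)(C)C)c3)oc12
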